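## The problem

Target 20 is a (2S)-flavanone: a 5,7-dihydroxychroman-4-one (rings A and C) carrying ring B at C2. Ring B has a 4'-methoxy group flanked by a prenyl group at C5' and an (E)-3-hydroxy-3-methylbut-1-enyl group at C3'. C2 is the only stereocentre and nothing in the molecule can relay configuration to it, so it must be set by a reagent. Once set it must be kept away from the base-induced ring opening of the β-aryloxy ketone, which racemises flavanones. The two five-carbon chains on ring B differ in oxidation level and must enter at defined positions ortho to the methoxy group. The tertiary allylic alcohol conjugated with ring B ionises and dehydrates under acid. The two alkenes exclude hydrogenolysis, free borane and electrophilic oxidants. The phloroglucinol hydroxyls of ring A therefore need protecting groups that leave under buffered fluoride. The enabling feature is that O1 joins the benzylic stereocentre C2 to C8a of ring A. C8a is one of three mutually meta oxygenated carbons, so in 2,4,6-trihydroxybenzaldehyde the formyl carbon maps onto C4 and one ortho hydroxyl can become a triflate at C8a. Ring C can then be closed by forming O1–C8a from a secondary carbinol whose C2–O bond already exists and is never broken.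

## Retrosynthesis

Flavanone numbering (O1, C2, C3, C4, C4a, C8a) is used for the open-chain precursors as well.

**End game, 20 back to 17.** The two aryl silyl ethers of 19 are removed last, the C4 ketone of 19 comes from the alcohol of 18, and 18 comes from the bis(triethylsilyl) ether 17. Carrying C4 as a silyl ether through ring closure means no β-hydroxy or β-aryloxy ketone is exposed to base before C2 is locked into the ring. The price is two redox and protecting-group steps. They require triethylsilyl cleavage that spares aryl triisopropylsilyl ethers, a neutral oxidation and a buffered fluoride.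

**Key cut, 17 to 16: O1–C8a.** Cutting O1–C2 instead would make the stereocentre the site of substitution at a p-methoxybenzylic carbon. Cutting C4–C4a would need an aryl anion or a strong acid next to a β-aryloxy carbonyl. Cutting O1–C8a leaves C2 a spectator. Precursor 16 is acyclic, carries one free hydroxyl and an aryl triflate, and its C4 configuration is irrelevant. The forward reaction, a palladium-catalysed intramolecular aryl etherification, must let C–O reductive elimination outrun β-hydride elimination of the secondary alkoxide.

**C2 stereocentre, 16 to 15.** The C2–H bond is cut, giving aryl ketone 15. An unhindered aryl alkyl ketone is the best-behaved substrate class for oxazaborolidine-catalysed reduction. The reductant must tolerate two alkenes and must override the racemic silyloxy centre at C4.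

**C3–C4 bond, 15 to 14 to 9 + 12.** Removing the silyl groups gives aldol 14, and the aldol cut divides the molecule into ring B methyl ketone 9 and ring A aldehyde 12, of similar size. Aldehyde 12 cannot enolise, so the crossed aldol is unambiguous. It must be run cold and the adduct silylated at once, because 14 can revert or dehydrate.

**Ring A, 12 to 11 to 10.** The S–O and Si–O bonds are cut back to 2,4,6-trihydroxybenzaldehyde 10. The hydrogen bond between an ortho hydroxyl and the formyl group differentiates the three hydroxyls: two are silylated (11) and the chelated one is triflated (12).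

**Ring B, 9 to 1.** The aryl–vinyl bond of 9 is cut (Heck reaction of bromide 7 with alcohol 8). The prenyl group of 7 is traced to the allyl group of 5 by cross-metathesis with 6. Compound 5 comes from phenol 4 by methylation, 4 from allyl ether 3 by Claisen rearrangement, and 3 from bromophenol 1 and allyl bromide 2. Direct C-prenylation of 1 would be shorter, but competes with O-alkylation on an electron-poor phenoxide. Claisen rearrangement of a prenyl ether would deliver the branched 1,1-dimethylallyl isomer. The allyl/Claisen/metathesis sequence fixes the position and the linear connectivity.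

## Roads not taken

**Alternative 1:** The cut is at the two aryl–CH2 bonds of ring B, leading back to (2S)-naringenin A2, whose C2 centre is bought rather than made. In the forward key step an aromatic prenyltransferase transfers the dimethylallyl group of dimethylallyl diphosphate A3 twice, ortho to the 4'-hydroxyl, to give (2S)-3',5'-diprenylnaringenin A1.
- Merits: no protecting groups up to A1, the flavanone core arrives intact, and the step count is far lower than in the chosen plan.
- Weak points: A1 carries two identical prenyl groups, and only one must become the E-hydroxybutenyl unit. A Schenck ene reaction with reduction would give the right functionality but cannot tell the two chains apart, so a statistical mixture with bis-oxidised and secondary allylic isomers is expected.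
- The 4'-hydroxyl, flanked by two chains, would have to be methylated beside the more acidic 7-hydroxyl, which brings protecting groups back.
- Double regioselective prenylation by an enzyme on this substrate is not assured.
- Comparison: this road is clearly better in step economy. The chosen plan sets against it that each ring B substituent enters by a position-defined reaction and that the two chains are different from the moment they are made.

**Alternative 2:** The cut is at C4–C4a. In the forward key step t-BuLi effects bromine–lithium exchange at C4a of the aryl ether Weinreb amide A5, and the aryllithium attacks the amide carbonyl to give the (2S)-flavanone 5,7-bis(allyl) ether A4.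
- Merits: C4 arrives at the ketone oxidation level, so no C4 protecting group, no selective desilylation and no oxidation are needed. A4 is two steps closer to 20 than 17 is. The chelated tetrahedral intermediate prevents over-addition.
- Weak points: A5 already holds the C2–O aryl ether β to a carbonyl group. Any deprotonation α to the amide expels the ring A phenoxide and destroys C2.
- The free tertiary alcohol consumes organolithium, and allyl aryl ethers can be metalated at the allylic position.
- Making A5 requires forming the C2–O aryl ether with defined configuration at a p-methoxybenzylic carbon, where ionisation erodes stereochemistry.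
- Comparison: this road is shorter after ring closure. The chosen plan sets against it a C2–O bond that is made by ketone reduction and never exposed to substitution or strong base.

**Alternative 3:** The cut is at C2–C3. In the forward key step Rh2(PTTL)4 (ligand enantiomer chosen for the 2S product) decomposes diazoketone A7, and the carbenoid at C3 inserts into one enantiotopic benzylic C–H bond of the O–CH2 group. This closes ring C, sets C2 and gives the (2S)-flavanone tris(silyl) ether A6.
- Merits: a single catalytic step makes the ring, a skeletal bond and the stereocentre from an achiral precursor, and ring B enters by simple O-benzylation. In stereochemical economy this is the most attractive road.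
- Weak points: the ether oxygen sits where it can form a five-membered oxonium ylide with the carbenoid. Collapse of that ylide by a 1,2-benzyl shift leads to a ring-contracted skeleton and usually outruns six-membered C–H insertion.
- An acceptor-only carbenoid can also cyclopropanate the prenyl and styrenyl alkenes or add to the electron-rich ring A.
- Its enantioselectivity in six-ring insertion is not dependable.
- Comparison: if it worked it would be shorter and would create C2 catalytically at the ring-closing stage. The chosen plan sets against it a stereocentre from an aryl ketone reduction of predictable sense, and a ring closure whose main competitor is addressed by ligand choice.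

Key step: step 11

## Route

Assumption: compounds 14 and 15 are racemic at the carbon that becomes C4, and 16, 17 and 18 are carried as mixtures of C4 epimers, because this centre is erased in step 13. Compounds 1, 2, 6, 8 and 10 are taken to be commercial.

Abbreviations in names: Ar = 3-[(1E)-3-hydroxy-3-methylbut-1-en-1-yl]-4-methoxy-5-(3-methylbut-2-en-1-yl)phenyl; Ar(TES) = the same group with the tertiary hydroxyl as its triethylsilyl ether; TIPS = triisopropylsilyl; TES = triethylsilyl.

Step 1
Reactants: 1 1-(3-bromo-4-hydroxyphenyl)ethanone; 2 allyl bromide (3-bromoprop-1-ene)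
Product: 3 1-[3-bromo-4-(prop-2-en-1-yloxy)phenyl]ethanone
Conditions: K2CO3, acetone, reflux
Reagents that add atoms: none
Why: Williamson ether synthesis; the phenoxide of 1, acidified by the para-acetyl and ortho-bromo groups, is alkylated on oxygen by the allylic bromide.

Step 2
Reactants: 3 1-[3-bromo-4-(prop-2-en-1-yloxy)phenyl]ethanone
Product: 4 1-[3-bromo-4-hydroxy-5-(prop-2-en-1-yl)phenyl]ethanone
Conditions: N,N-diethylaniline, 195 °C
Reagents that add atoms: none
Why: Aromatic Claisen rearrangement; the [3,3] shift can end only at the one ortho carbon that bears hydrogen, and tautomerisation of the dienone restores the phenol with a linear allyl group.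

Step 3
Reactants: 4 1-[3-bromo-4-hydroxy-5-(prop-2-en-1-yl)phenyl]ethanone
Product: 5 1-[3-bromo-4-methoxy-5-(prop-2-en-1-yl)phenyl]ethanone
Conditions: MeI, K2CO3, DMF, rt
Reagents that add atoms: iodomethane, CI
Why: Williamson O-methylation of an acidic phenol; capping the hydroxyl also keeps the ortho-allylphenol from cyclising or binding ruthenium in the next step.

Step 4
Reactants: 5 1-[3-bromo-4-methoxy-5-(prop-2-en-1-yl)phenyl]ethanone; 6 2-methylbut-2-ene
Product: 7 1-[3-bromo-4-methoxy-5-(3-methylbut-2-en-1-yl)phenyl]ethanone
Conditions: second-generation Grubbs catalyst RuCl2(PCy3)(H2IMes)(=CHPh) (3 mol%), 2-methylbut-2-ene/CH2Cl2, 40 °C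
Reagents that add atoms: none
Why: Olefin cross-metathesis of a terminal alkene with a trisubstituted partner in excess; the isopropylidene end is transferred and propene is lost, while the aryl bromide and ketone are inert to the ruthenium carbene.

Step 5
Reactants: 7 1-[3-bromo-4-methoxy-5-(3-methylbut-2-en-1-yl)phenyl]ethanone; 8 2-methylbut-3-en-2-ol
Product: 9 1-[3-[(1E)-3-hydroxy-3-methylbut-1-en-1-yl]-4-methoxy-5-(3-methylbut-2-en-1-yl)phenyl]ethanone
Conditions: Pd(OAc)2 (5 mol%), P(o-tol)3, Et3N, DMF, 100 °C
Reagents that add atoms: none
Why: Heck reaction; the arylpalladium species adds to the unsubstituted terminus of the monosubstituted alkene, and because the carbinol carbon is quaternary, syn β-hydride elimination can only give the conjugated E alkene; the trisubstituted prenyl alkene does not insert.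

Step 6
Reactants: 10 2,4,6-trihydroxybenzaldehyde
Product: 11 2-hydroxy-4,6-bis(triisopropylsilyloxy)benzaldehyde
Conditions: TIPSCl (2.1 equiv), imidazole, DMF, 0 °C to rt
Reagents that add atoms: chlorotriisopropylsilane, CC(C)[Si](Cl)(C(C)C)C(C)C
Why: Silylation of phenols; the para hydroxyl and one ortho hydroxyl react, after which the last hydroxyl is held in a hydrogen bond to the formyl group and resists the bulky silyl chloride.

Step 7
Reactants: 11 2-hydroxy-4,6-bis(triisopropylsilyloxy)benzaldehyde
Product: 12 2-formyl-3,5-bis(triisopropylsilyloxy)phenyl trifluoromethanesulfonate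
Conditions: Tf2O, pyridine, CH2Cl2, −20 to 0 °C
Reagents that add atoms: trifluoromethanesulfonic anhydride, O=S(=O)(OS(=O)(=O)C(F)(F)F)C(F)(F)F
Why: O-Sulfonylation of the chelated phenol by the strongly electrophilic anhydride; aryl triisopropylsilyl ethers and the aldehyde are inert to these conditions.

Step 8
Reactants: 9 1-[3-[(1E)-3-hydroxy-3-methylbut-1-en-1-yl]-4-methoxy-5-(3-methylbut-2-en-1-yl)phenyl]ethanone; 12 2-formyl-3,5-bis(triisopropylsilyloxy)phenyl trifluoromethanesulfonate
Product: 14 rac-2-[1-hydroxy-3-oxo-3-Ar-propyl]-3,5-bis(triisopropylsilyloxy)phenyl trifluoromethanesulfonate, via dilithium enolate 13 (not isolated)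
Conditions: LiN(SiMe3)2 (2.05 equiv), THF, −78 °C; then 12, −78 °C; AcOH quench at −78 °C
Reagents that add atoms: none
Why: Directed aldol addition of a preformed lithium enolate to a non-enolisable aldehyde; the amide base is too weak to metalate the ring beside the triflate, and the cold quench forestalls retro-aldol cleavage, dehydration and oxygen-to-oxygen transfer of silyl or triflyl groups in the aldolate. The new carbinol is racemic, which is harmless because it becomes the C4 carbonyl.

Step 9
Reactants: 14 rac-2-[1-hydroxy-3-oxo-3-Ar-propyl]-3,5-bis(triisopropylsilyloxy)phenyl trifluoromethanesulfonate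
Product: 15 rac-2-[3-oxo-3-Ar(TES)-1-(triethylsilyloxy)propyl]-3,5-bis(triisopropylsilyloxy)phenyl trifluoromethanesulfonate
Conditions: TESOTf (2.5 equiv), 2,6-lutidine, CH2Cl2, −78 to 0 °C
Reagents that add atoms: triethylsilyl trifluoromethanesulfonate, CC[Si](CC)(CC)OS(=O)(=O)C(F)(F)F
Why: Silylation with a silyl triflate and a hindered pyridine base, reactive enough for both the di-ortho-substituted benzylic carbinol and the tertiary alcohol; capping the aldol hydroxyl closes the retro-aldol and elimination pathways for all later steps.

Step 10
Reactants: 15 rac-2-[3-oxo-3-Ar(TES)-1-(triethylsilyloxy)propyl]-3,5-bis(triisopropylsilyloxy)phenyl trifluoromethanesulfonate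
Product: 16 2-[(3S)-3-hydroxy-3-Ar(TES)-1-(triethylsilyloxy)propyl]-3,5-bis(triisopropylsilyloxy)phenyl trifluoromethanesulfonate (both epimers at C1 of the propyl chain)
Conditions: (R)-2-methyl-CBS-oxazaborolidine (0.3 equiv), catecholborane (2 equiv), toluene, −78 to −40 °C; MeOH, then pH 7 buffer
Reagents that add atoms: none
Why: Corey–Bakshi–Shibata reduction; the ketone binds the catalyst boron with the aryl group as the large substituent, and hydride from the nitrogen-bound catecholborane is delivered to the Re face, so the (R)-catalyst gives the S carbinol under catalyst control in both C4 epimers. Catecholborane does not hydroborate the two alkenes at this temperature.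

Step 11
Reactants: 16 2-[(3S)-3-hydroxy-3-Ar(TES)-1-(triethylsilyloxy)propyl]-3,5-bis(triisopropylsilyloxy)phenyl trifluoromethanesulfonate
Product: 17 (2S)-2-Ar(TES)-4-(triethylsilyloxy)-5,7-bis(triisopropylsilyloxy)chroman (both epimers at C4)
Conditions: Pd(OAc)2 (5 mol%), 2-(di-tert-butylphosphino)-1,1'-binaphthyl (7.5 mol%), K3PO4 (2 equiv), toluene, 80 °C
Reagents that add atoms: none
Why: Pd(OAc)2 is reduced in the flask to zerovalent palladium carrying one bulky di-tert-butyl biarylphosphine, which adds oxidatively to the C8a–OTf bond; phosphate then removes the proton of the palladium-bound C2 hydroxyl to give a seven-membered aryl(alkoxo)palladium chelate, and C–O reductive elimination releases ring C. The closest known reaction type is the palladium-catalysed intramolecular etherification (Buchwald–Hartwig C–O coupling) of secondary alcohols with aryl halides and triflates to give 2-substituted chromans. Ring C closes in a six-membered mode by O-arylation at C8a, the palladacycle contracting by one atom on reductive elimination. No stereocentre is created, and C2 keeps its S configuration because its C–O bond is never broken and the weakly basic, non-polar medium gives it no way to ionise. The step needs reductive elimination to outrun β-hydride elimination of the alkoxide (which would oxidise C2 and reduce C8a) and S–O cleavage of the triflate. The electron-rich hindered phosphine, the chelate geometry, the insoluble weak base and the position of C8a meta to both silyloxy groups secure this. The C2 hydroxyl is the only free hydroxyl, and C4 is a silyl ether, so retro-aldol cleavage and dehydration cannot intervene.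

Step 12
Reactants: 17 (2S)-2-Ar(TES)-4-(triethylsilyloxy)-5,7-bis(triisopropylsilyloxy)chroman
Product: 18 (2S)-2-Ar-5,7-bis(triisopropylsilyloxy)chroman-4-ol (both epimers at C4)
Conditions: HF·pyridine, pyridine, THF, 0 °C to rt
Reagents that add atoms: none
Why: Buffered fluoride desilylation; the small triethylsilyl groups on aliphatic oxygen are cleaved much faster than the bulky aryl triisopropylsilyl ethers, and excess pyridine keeps the medium too weakly acidic to ionise the electron-rich benzylic C4–O bond or the tertiary allylic alcohol.

Step 13
Reactants: 18 (2S)-2-Ar-5,7-bis(triisopropylsilyloxy)chroman-4-ol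
Product: 19 (2S)-2-Ar-5,7-bis(triisopropylsilyloxy)chroman-4-one
Conditions: Dess–Martin periodinane, NaHCO3, CH2Cl2, 0 °C to rt
Reagents that add atoms: none
Why: Dess–Martin oxidation of the secondary benzylic alcohol; the tertiary alcohol cannot be oxidised, both C4 epimers converge on one ketone, and the neutral buffered medium leaves C2 and the alkenes untouched.

Step 14
Reactants: 19 (2S)-2-Ar-5,7-bis(triisopropylsilyloxy)chroman-4-one
Product: 20 (2S)-5,7-dihydroxy-2-[3-[(1E)-3-hydroxy-3-methylbut-1-en-1-yl]-4-methoxy-5-(3-methylbut-2-en-1-yl)phenyl]-2,3-dihydro-4H-chromen-4-one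
Conditions: TBAF, AcOH (1:1), THF, 0 °C
Reagents that add atoms: none
Why: Fluoride cleavage of the two aryl silyl ethers; acetic acid protonates the phenoxides as they form, so the flavanone does not open by β-elimination (which would racemise C2), and no acid strong enough to ionise the tertiary allylic alcohol is present.

## Compound list

1 | 1-(3-bromo-4-hydroxyphenyl)ethanone | CC(=O)c1ccc(O)c(Br)c1 | starting material
2 | allyl bromide | C=CCBr | starting material
3 | 1-[3-bromo-4-(prop-2-en-1-yloxy)phenyl]ethanone | CC(=O)c1ccc(OCC=C)c(Br)c1 | intermediate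
4 | 1-[3-bromo-4-hydroxy-5-(prop-2-en-1-yl)phenyl]ethanone | CC(=O)c1cc(Br)c(O)c(CC=C)c1 | intermediate
5 | 1-[3-bromo-4-methoxy-5-(prop-2-en-1-yl)phenyl]ethanone | CC(=O)c1cc(Br)c(OC)c(CC=C)c1 | intermediate
6 | 2-methylbut-2-ene | CC=C(C)C | starting material
7 | 1-[3-bromo-4-methoxy-5-(3-methylbut-2-en-1-yl)phenyl]ethanone | CC(=O)c1cc(Br)c(OC)c(CC=C(C)C)c1 | intermediate
8 | 2-methylbut-3-en-2-ol | C=CC(C)(C)O | starting material
9 | 1-[3-[(1E)-3-hydroxy-3-methylbut-1-en-1-yl]-4-methoxy-5-(3-methylbut-2-en-1-yl)phenyl]ethanone | CC(=O)c1cc(/C=C/C(C)(C)O)c(OC)c(CC=C(C)C)c1 | intermediate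
10 | 2,4,6-trihydroxybenzaldehyde | O=Cc1c(O)cc(O)cc1O | starting material
11 | 2-hydroxy-4,6-bis(triisopropylsilyloxy)benzaldehyde | O=Cc1c(O)cc(O[Si](C(C)C)(C(C)C)C(C)C)cc1O[Si](C(C)C)(C(C)C)C(C)C | intermediate
12 | 2-formyl-3,5-bis(triisopropylsilyloxy)phenyl trifluoromethanesulfonate | O=Cc1c(OS(=O)(=O)C(F)(F)F)cc(O[Si](C(C)C)(C(C)C)C(C)C)cc1O[Si](C(C)C)(C(C)C)C(C)C | intermediate
13 | dilithium enolate of 9 (lithium enolate and lithium tertiary alkoxide) | [Li]OC(=C)c1cc(/C=C/C(C)(C)O[Li])c(OC)c(CC=C(C)C)c1 | intermediate
14 | rac-2-[1-hydroxy-3-oxo-3-Ar-propyl]-3,5-bis(triisopropylsilyloxy)phenyl trifluoromethanesulfonate | OC(CC(=O)c1cc(/C=C/C(C)(C)O)c(OC)c(CC=C(C)C)c1)c1c(OS(=O)(=O)C(F)(F)F)cc(O[Si](C(C)C)(C(C)C)C(C)C)cc1O[Si](C(C)C)(C(C)C)C(C)C | intermediate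
15 | rac-2-[3-oxo-3-Ar(TES)-1-(triethylsilyloxy)propyl]-3,5-bis(triisopropylsilyloxy)phenyl trifluoromethanesulfonate | CC[Si](CC)(CC)OC(CC(=O)c1cc(/C=C/C(C)(C)O[Si](CC)(CC)CC)c(OC)c(CC=C(C)C)c1)c1c(OS(=O)(=O)C(F)(F)F)cc(O[Si](C(C)C)(C(C)C)C(C)C)cc1O[Si](C(C)C)(C(C)C)C(C)C | intermediate
16 | 2-[(3S)-3-hydroxy-3-Ar(TES)-1-(triethylsilyloxy)propyl]-3,5-bis(triisopropylsilyloxy)phenyl trifluoromethanesulfonate, both epimers at the silyloxy carbon | O[C@@H](CC(O[Si](CC)(CC)CC)c1c(OS(=O)(=O)C(F)(F)F)cc(O[Si](C(C)C)(C(C)C)C(C)C)cc1O[Si](C(C)C)(C(C)C)C(C)C)c1cc(CC=C(C)C)c(OC)c(/C=C/C(C)(C)O[Si](CC)(CC)CC)c1 | intermediate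
17 | (2S)-2-Ar(TES)-4-(triethylsilyloxy)-5,7-bis(triisopropylsilyloxy)chroman, both epimers at C4 | COc1c(/C=C/C(C)(C)O[Si](CC)(CC)CC)cc([C@@H]2CC(O[Si](CC)(CC)CC)c3c(O[Si](C(C)C)(C(C)C)C(C)C)cc(O[Si](C(C)C)(C(C)C)C(C)C)cc3O2)cc1CC=C(C)C | intermediate
18 | (2S)-2-Ar-5,7-bis(triisopropylsilyloxy)chroman-4-ol, both epimers at C4 | COc1c(/C=C/C(C)(C)O)cc([C@@H]2CC(O)c3c(O[Si](C(C)C)(C(C)C)C(C)C)cc(O[Si](C(C)C)(C(C)C)C(C)C)cc3O2)cc1CC=C(C)C | intermediate
19 | (2S)-2-Ar-5,7-bis(triisopropylsilyloxy)chroman-4-one | COc1c(/C=C/C(C)(C)O)cc([C@@H]2CC(=O)c3c(O[Si](C(C)C)(C(C)C)C(C)C)cc(O[Si](C(C)C)(C(C)C)C(C)C)cc3O2)cc1CC=C(C)C | intermediate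
20 | (2S)-5,7-dihydroxy-2-[3-[(1E)-3-hydroxy-3-methylbut-1-en-1-yl]-4-methoxy-5-(3-methylbut-2-en-1-yl)phenyl]-2,3-dihydro-4H-chromen-4-one | COc1c(/C=C/C(C)(C)O)cc([C@@H]2CC(=O)c3c(O)cc(O)cc3O2)cc1CC=C(C)C | target

## Step count and least certain steps

Total step count: 14. Longest linear sequence: 12 steps (steps 1 to 5, then 8 to 14); steps 6 and 7 form the ring A branch.

**Step 11 (key step).** The most likely failure is β-hydride elimination from the secondary palladium alkoxide, which oxidises C2 and reduces C8a. Next come S–O cleavage of the triflate by alkoxide or phosphate, and base-induced 1,3 oxygen-to-oxygen migration of the triethylsilyl group, which parks the substrate as an alkoxide that cannot cyclise. Fallback: ring C is closed at O1–C2 with inversion instead. Setting out from 15, reduction with the enantiomeric (S)-oxazaborolidine and catecholborane should give the (3R)-carbinol F1. Miyaura borylation of the triflate (PdCl2(dppf), bis(pinacolato)diboron, KOAc, dioxane, 80 °C) should give the aryl pinacol boronate F2. Oxidation with NaBO3·4H2O in aqueous THF should give the phenol F3. Mitsunobu cyclisation (PPh3, diisopropyl azodicarboxylate, THF, 0 °C) should then displace the activated benzylic hydroxyl by the phenol with inversion, returning to the route at 17.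

**Step 8.** The aldolate of a hindered, electron-rich aldehyde may revert, dehydrate, or pass a silyl or triflyl group from a ring A oxygen to the new alkoxide before the quench. Fallback: a Mukaiyama aldol addition, which avoids any alkoxide. Setting out from 9, TESOTf (2.2 equiv) and Et3N in CH2Cl2 should give the triethylsilyl enol ether with silylated tertiary alcohol F4. Addition of F4 to 12 with BF3·OEt2 in CH2Cl2 at −78 °C should give the mono-silylated aldol F5. Silylation of F5 with TESOTf and 2,6-lutidine returns to the route at 15.

**Step 12.** The C4–O bond is benzylic to a ring with ortho and para oxygens and may ionise under the acidic fluoride, leading to elimination towards the flav-3-ene. The tertiary silyl ether may be cleaved incompletely, or an aryl silyl ether may be lost early. Fallback: the order of deprotection and oxidation is reversed. Setting out from 17, TBAF buffered with AcOH in THF should remove all four silyl groups to give the (2S)-flavan-4,5,7-triol F6. Activated MnO2 in acetone at rt should oxidise the benzylic C4 alcohol, activated by the ortho and para hydroxyls, without touching the tertiary alcohol. The route is rejoined at 20.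

**Step 10.** Catalyst control may be incomplete in the mismatched C4 epimer, eroding the configuration at C2. If a more reactive borane is needed for conversion, hydroboration of the prenyl or styrenyl alkene becomes a risk. Fallback: the hydride source and mechanism are changed to asymmetric transfer hydrogenation with RuCl[(S,S)-TsDPEN](p-cymene) and HCO2Na in aqueous DMF. This metal–ligand bifunctional catalyst does not reduce isolated alkenes and gives the S carbinol from aryl alkyl ketones. The fallback sets out from 15 and returns at 16, and no new compound arises (F0).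

## Further compounds

F1 | step 11 | 2-[(3R)-3-hydroxy-3-Ar(TES)-1-(triethylsilyloxy)propyl]-3,5-bis(triisopropylsilyloxy)phenyl trifluoromethanesulfonate | O[C@H](CC(O[Si](CC)(CC)CC)c1c(OS(=O)(=O)C(F)(F)F)cc(O[Si](C(C)C)(C(C)C)C(C)C)cc1O[Si](C(C)C)(C(C)C)C(C)C)c1cc(CC=C(C)C)c(OC)c(/C=C/C(C)(C)O[Si](CC)(CC)CC)c1
F2 | step 11 | (1R)-1-Ar(TES)-3-[2-(4,4,5,5-tetramethyl-1,3,2-dioxaborolan-2-yl)-4,6-bis(triisopropylsilyloxy)phenyl]-3-(triethylsilyloxy)propan-1-ol | O[C@H](CC(O[Si](CC)(CC)CC)c1c(B2OC(C)(C)C(C)(C)O2)cc(O[Si](C(C)C)(C(C)C)C(C)C)cc1O[Si](C(C)C)(C(C)C)C(C)C)c1cc(CC=C(C)C)c(OC)c(/C=C/C(C)(C)O[Si](CC)(CC)CC)c1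
F3 | step 11 | 2-[(3R)-3-hydroxy-3-Ar(TES)-1-(triethylsilyloxy)propyl]-3,5-bis(triisopropylsilyloxy)phenol | O[C@H](CC(O[Si](CC)(CC)CC)c1c(O)cc(O[Si](C(C)C)(C(C)C)C(C)C)cc1O[Si](C(C)C)(C(C)C)C(C)C)c1cc(CC=C(C)C)c(OC)c(/C=C/C(C)(C)O[Si](CC)(CC)CC)c1
F4 | step 8 | triethyl[(1-Ar(TES)-ethenyl)oxy]silane (triethylsilyl enol ether of 9 with silylated tertiary alcohol) | C=C(O[Si](CC)(CC)CC)c1cc(/C=C/C(C)(C)O[Si](CC)(CC)CC)c(OC)c(CC=C(C)C)c1
F5 | step 8 | rac-2-[1-hydroxy-3-oxo-3-Ar(TES)-propyl]-3,5-bis(triisopropylsilyloxy)phenyl trifluoromethanesulfonate | OC(CC(=O)c1cc(/C=C/C(C)(C)O[Si](CC)(CC)CC)c(OC)c(CC=C(C)C)c1)c1c(OS(=O)(=O)C(F)(F)F)cc(O[Si](C(C)C)(C(C)C)C(C)C)cc1O[Si](C(C)C)(C(C)C)C(C)C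
F6 | step 12 | (2S)-2-Ar-chroman-4,5,7-triol, both epimers at C4 | COc1c(/C=C/C(C)(C)O)cc([C@@H]2CC(O)c3c(O)cc(O)cc3O2)cc1CC=C(C)C
F0 | step 10 | none | none
A1 | alternative 1 | (2S)-3',5'-diprenylnaringenin | CC(C)=CCc1cc([C@@H]2CC(=O)c3c(O)cc(O)cc3O2)cc(CC=C(C)C)c1O
A2 | alternative 1 | (2S)-naringenin | Oc1ccc([C@@H]2CC(=O)c3c(O)cc(O)cc3O2)cc1
A3 | alternative 1 | dimethylallyl diphosphate | CC(C)=CCOP(=O)(O)OP(=O)(O)O
A4 | alternative 2 | (2S)-flavanone 5,7-bis(allyl) ether | COc1c(/C=C/C(C)(C)O)cc([C@@H]2CC(=O)c3c(OCC=C)cc(OCC=C)cc3O2)cc1CC=C(C)C
A5 | alternative 2 | (3S)-3-[2-bromo-3,5-bis(prop-2-en-1-yloxy)phenoxy]-3-Ar-N-methoxy-N-methylpropanamide | CON(C)C(=O)C[C@H](Oc1cc(OCC=C)cc(OCC=C)c1Br)c1cc(CC=C(C)C)c(OC)c(/C=C/C(C)(C)O)c1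
A6 | alternative 3 | (2S)-flavanone tris(silyl) ether | COc1c(/C=C/C(C)(C)O[Si](CC)(CC)CC)cc([C@@H]2CC(=O)c3c(O[Si](C)(C)C(C)(C)C)cc(O[Si](C)(C)C(C)(C)C)cc3O2)cc1CC=C(C)C
A7 | alternative 3 | 2-diazo-1-[2-(Ar(TES)-methoxy)-4,6-bis(tert-butyldimethylsilyloxy)phenyl]ethanone | [N-]=[N+]=CC(=O)c1c(OCc2cc(CC=C(C)C)c(OC)c(/C=C/C(C)(C)O[Si](CC)(CC)CC)c2)cc(O[Si](C)(C)C(C)(C)C)cc1O[Si](C)(C)C(C)(C)C
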